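Skeleton numbering used below: C1 quaternary ring-fusion carbon, C2/C3 cyclopentane CH2 groups, C4 isopropyl carbinol, C5 ring-fusion CH, C6 acyloxy carbon, C7, C8 (methyl) and C9 epoxide carbons, C10.
Cuts: the C6–O acyl bond and the epoxide C–O bonds; then C2–C3 of the cyclopentane, as ring-closing metathesis of two vinyl groups followed by saturation; then C4–isopropyl and C4–C3 (organometallic additions to a C4 carboxyl).
Further cuts: C8=C9 (first metathesis), C1–C5 ([3,3] ester-enolate Claisen rearrangement) and the allyl ester C–O bond, back to an (E)-dienol and a C6-hydroxy ester.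
Forward: acyclic allyl β-hydroxy ester → Claisen (C1–C5) → cycloheptene ring → C4 carbinol → cyclopentene ring (key) → saturation → epoxide → 3,4-dimethoxybenzoate.
Stereochemistry: C6 from ethyl (3R)-4-chloro-3-hydroxybutanoate; C5 and quaternary C1 from the chelated dianion Claisen (anti to the C6 alkoxide, chair, E-alkene); C4 by chelation/Felkin-controlled isopropyl addition; C8/C9 by C6-hydroxyl-directed epoxidation.
Enabling feature: C1 and C4, the two fully substituted carbons flanking C2–C3, each carry a terminal vinyl group held trans and gauche on the cycloheptene (C1 and, through C4, C5), forming a 1,6-diene; the only other alkene (C8=C9) is trisubstituted and endocyclic.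

Key step: step 10

Remark: pent-1-en-4-yne, ethyl (3R)-4-chloro-3-hydroxybutanoate and 3,4-dimethoxybenzoyl chloride are taken as purchasable; locants inside systematic names follow nomenclature rules, while C1–C10 in the text are the skeleton numbering above.

Step 1
Reactants: 1 pent-1-en-4-yne
Product: 3 (2E)-3-methylhexa-2,5-dien-1-ol, via alkenylalane 2 (not isolated)
Conditions: Me3Al, Cp2ZrCl2 (cat.), CH2Cl2, 0 °C to rt; then (CH2O)n, rt; aq. HCl
Reagents that add atoms: trimethylaluminium C[Al](C)C; formaldehyde (from paraformaldehyde) C=O
Why: Cp2ZrCl2-catalysed syn-carboalumination of the terminal alkyne (Negishi carboalumination) places methyl on the internal carbon and aluminium on the terminal carbon on the same side, and the alkenylalane should be captured by formaldehyde with retention to give the E-trisubstituted allylic alcohol, the unactivated terminal alkene being much less reactive.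

Step 2
Reactants: 4 ethyl (3R)-4-chloro-3-hydroxybutanoate
Product: 5 ethyl [(2R)-oxiran-2-yl]acetate
Conditions: Ag2O, 1,2-dimethoxyethane, reflux
Reagents that add atoms: none
Why: Intramolecular Williamson-type closure (the hydroxyl displaces the primary chloride with silver assistance) forms the oxirane without touching the carbinol carbon, so its configuration is retained, and the non-basic medium should avoid elimination to the 4-hydroxybut-2-enoate.

Step 3
Reactants: 5 ethyl [(2R)-oxiran-2-yl]acetate
Product: 6 ethyl (3S)-3-hydroxy-5-methylhex-5-enoate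
Conditions: CH2=C(CH3)MgBr, CuI (cat.), THF, −78 to −30 °C; aq. NH4Cl
Reagents that add atoms: isopropenylmagnesium bromide CC(=C)[Mg]Br
Why: CuI-catalysed Grignard opening of the monosubstituted epoxide proceeds by SN2 attack at its CH2 carbon and at low temperature should outrun addition to the ester, so the carbinol stereocentre is carried over unchanged (the descriptor becomes S only through the change of priorities).

Step 4
Reactants: 6 ethyl (3S)-3-hydroxy-5-methylhex-5-enoate; 3 (2E)-3-methylhexa-2,5-dien-1-ol
Product: 7 (2E)-3-methylhexa-2,5-dien-1-yl (3S)-3-hydroxy-5-methylhex-5-enoate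
Conditions: Ti(OEt)4 (cat.), toluene, 100 °C, 4 Å molecular sieves
Reagents that add atoms: none
Why: Ti(OEt)4-catalysed transesterification exchanges the ethoxy group for the primary allylic alkoxide under nearly neutral conditions that should leave the β-hydroxyl, its stereocentre and the E-alkene untouched, removal of ethanol driving the equilibrium.

Step 5
Reactants: 7 (2E)-3-methylhexa-2,5-dien-1-yl (3S)-3-hydroxy-5-methylhex-5-enoate
Product: 9 (2S,3S)-3-hydroxy-5-methyl-2-[(3S)-3-methylhexa-1,5-dien-3-yl]hex-5-enoic acid, via dilithium enolate alkoxide 8 (not isolated)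
Conditions: lithium diisopropylamide (2.2 equiv), THF, −78 °C to rt, then 50 °C; aq. HCl
Reagents that add atoms: none
Why: Double deprotonation gives a lithium-chelated enolate alkoxide of fixed geometry (the Fráter–Seebach dianion) whose [3,3]-sigmatropic ester-enolate Claisen rearrangement (Ireland–Claisen type) should pass through a chair on the enolate face anti to the C7 chain of the chelate, which sets C5 anti to the C6 hydroxyl, while the E-alkene places the CH2 arm (future C10) equatorial and the methyl axial at the migrating terminus and so sets quaternary C1; the vinyl group released at C1 carries the future C2.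

Step 6
Reactants: 9 (2S,3S)-3-hydroxy-5-methyl-2-[(3S)-3-methylhexa-1,5-dien-3-yl]hex-5-enoic acid
Product: 10 (1S,2S,7S)-2-ethenyl-7-hydroxy-2,5-dimethylcyclohept-4-ene-1-carboxylic acid
Conditions: second-generation Grubbs catalyst RuCl2(=CHPh)(H2IMes)(PCy3) (cat.), CH2Cl2 (high dilution), 40 °C
Reagents that add atoms: none
Why: Ring-closing metathesis should start at the unhindered allyl group and can close only onto the 2-methylallyl group (the vinyl group on the same quaternary carbon is a poor loading site and would give a cyclobutene), giving the cycloheptene with its trisubstituted C8=C9 bond and ethene, with no stereocentre involved.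

Step 7
Reactants: 10 (1S,2S,7S)-2-ethenyl-7-hydroxy-2,5-dimethylcyclohept-4-ene-1-carboxylic acid
Product: 11 (1S,2S,7S)-2-ethenyl-7-hydroxy-N-methoxy-N,2,5-trimethylcyclohept-4-ene-1-carboxamide
Conditions: MeNHOMe·HCl, EDC·HCl, HOBt (cat.), N-methylmorpholine, CH2Cl2, 0 °C to rt
Reagents that add atoms: N,O-dimethylhydroxylamine hydrochloride CNOC.Cl
Why: Carbodiimide coupling through the hydroxybenzotriazole active ester should acylate the much more nucleophilic amine in preference to the secondary hydroxyl and give the Weinreb amide without strongly basic conditions, so that C5, already in the more stable trans relation to the C6 hydroxyl, is not epimerised.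

Step 8
Reactants: 11 (1S,2S,7S)-2-ethenyl-7-hydroxy-N-methoxy-N,2,5-trimethylcyclohept-4-ene-1-carboxamide
Product: 12 1-[(1S,2S,7S)-2-ethenyl-7-hydroxy-2,5-dimethylcyclohept-4-en-1-yl]prop-2-en-1-one
Conditions: CH2=CHMgBr (excess), THF, 0 °C; inverse quench into cold aq. HCl
Reagents that add atoms: vinylmagnesium bromide C=C[Mg]Br
Why: The Grignard reagent (after deprotonating the hydroxyl) adds to the Weinreb amide to give a magnesium-chelated tetrahedral adduct that is stable until the cold acidic quench, so the vinyl ketone is released only when no nucleophile remains and over-addition, conjugate addition and oxa-Michael closure should be avoided; no stereocentre is formed.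

Step 9
Reactants: 12 1-[(1S,2S,7S)-2-ethenyl-7-hydroxy-2,5-dimethylcyclohept-4-en-1-yl]prop-2-en-1-one
Product: 13 (3S)-3-[(1S,2S,7S)-2-ethenyl-7-hydroxy-2,5-dimethylcyclohept-4-en-1-yl]-4-methylpent-1-en-3-ol
Conditions: i-PrMgCl, CeCl3, THF, −78 °C (ketone added to the reagent); aq. NH4Cl
Reagents that add atoms: isopropylmagnesium chloride CC(C)[Mg]Cl
Why: The organocerium reagent i-PrCeCl2 adds in 1,2-fashion without enolisation (organocerium carbonyl addition), and both the six-membered chelate between the C6 alkoxide and the ketone oxygen and the Felkin–Anh model direct the isopropyl group to the carbonyl face opposite the quaternary C1 substituent of C5, which should set C4 with its oxygen on the side of C6 as in the target.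

Step 10
Reactants: 13 (3S)-3-[(1S,2S,7S)-2-ethenyl-7-hydroxy-2,5-dimethylcyclohept-4-en-1-yl]-4-methylpent-1-en-3-ol
Product: 14 (3S,3aS,4S,8aS)-6,8a-dimethyl-3-(propan-2-yl)-3,3a,4,5,8,8a-hexahydroazulene-3,4-diol
Conditions: second-generation Hoveyda–Grubbs catalyst RuCl2(=CH-C6H4-2-OiPr)(H2IMes) (cat.), toluene (high dilution), 80 °C, argon sparge
Reagents that add atoms: none
Why: Ring-closing olefin metathesis by the Chauvin mechanism: the ruthenium alkylidene should load on the vinyl group of the tertiary allylic alcohol (helped by the hydroxyl), form a ruthenacyclobutane with the vinyl group on C1 and expel ethene, leaving the C2=C3 bond. The closest known reaction type is the ring-closing metathesis of 3-hydroxy-1,6-dienes to cyclopent-2-enols that carry a quaternary allylic carbon. The cyclopentene is closed as a 1,6-diene metathesis with the new double bond inside the ring, trans-fused to the cycloheptene because the vinyl on C1 and the carbinol substituent on C5 are already trans and gauche. No stereocentre is formed; C1, C4, C5 and C6 pass through unchanged and C2=C3 is saturated in step 11. The step needs chemoselectivity for the two terminal vinyl groups over the C8=C9 bond, which is trisubstituted, endocyclic and unstrained and should not engage, and ring closure over oligomerisation, which is secured by the five-ring size, the preorganised diene, high dilution and removal of ethene. The free diol is compatible with the catalyst.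

Step 11
Reactants: 14 (3S,3aS,4S,8aS)-6,8a-dimethyl-3-(propan-2-yl)-3,3a,4,5,8,8a-hexahydroazulene-3,4-diol
Product: 15 (3R,3aS,4S,8aR)-6,8a-dimethyl-3-(propan-2-yl)-1,2,3,3a,4,5,8,8a-octahydroazulene-3,4-diol
Conditions: 2-nitrobenzenesulfonohydrazide, Et3N, CH2Cl2, rt
Reagents that add atoms: none
Why: Diimide generated in the flask reduces alkenes by concerted syn transfer of two hydrogens at a rate that falls steeply with substitution, so the strained cis-disubstituted cyclopentene should be saturated while the trisubstituted cycloheptene bond survives, without hydrogenolysis of the allylic C–O bond and without creating a stereocentre.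

Step 12
Reactants: 15 (3R,3aS,4S,8aR)-6,8a-dimethyl-3-(propan-2-yl)-1,2,3,3a,4,5,8,8a-octahydroazulene-3,4-diol
Product: 16 (1R,4R,5S,6S,8R,9S)-8,9-epoxydaucane-4,6-diol (skeleton numbering; the epoxide of 15 on the face of the C6 hydroxyl)
Conditions: VO(acac)2 (cat.), t-BuOOH, CH2Cl2, 0 °C to rt
Reagents that add atoms: tert-butyl hydroperoxide CC(C)(C)OO
Why: In this VO(acac)2-catalysed hydroxyl-directed epoxidation the vanadate ester of the homoallylic C6 alcohol delivers the peroxide oxygen to the face of the C8=C9 bond syn to that hydroxyl, which is also the face away from the angular methyl group, and this should set C8 and C9.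

Step 13
Reactants: 16 (1R,4R,5S,6S,8R,9S)-8,9-epoxydaucane-4,6-diol; 17 3,4-dimethoxybenzoyl chloride
Product: 18 CNP0251065.1 (the C6 3,4-dimethoxybenzoate of 16)
Conditions: DMAP (cat.), Et3N, CH2Cl2, 0 °C to rt
Reagents that add atoms: none
Why: DMAP-catalysed acylation by the acid chloride (nucleophilic catalysis) should esterify only the secondary C6 hydroxyl, the tertiary C4 hydroxyl being too hindered, and the amine buffer keeps the epoxide from acid-induced opening; no stereocentre is touched.

Compound list
1 | pent-1-en-4-yne | C#CCC=C | starting material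
2 | (1E)-dimethyl(2-methylpenta-1,4-dien-1-yl)alumane (formed in the flask) | C=CC/C(C)=C/[Al](C)C | intermediate
3 | (2E)-3-methylhexa-2,5-dien-1-ol | C=CC/C(C)=C/CO | intermediate
4 | ethyl (3R)-4-chloro-3-hydroxybutanoate | CCOC(=O)C[C@@H](O)CCl | starting material
5 | ethyl [(2R)-oxiran-2-yl]acetate | CCOC(=O)C[C@@H]1CO1 | intermediate
6 | ethyl (3S)-3-hydroxy-5-methylhex-5-enoate | CCOC(=O)C[C@@H](O)CC(C)=C | intermediate
7 | (2E)-3-methylhexa-2,5-dien-1-yl (3S)-3-hydroxy-5-methylhex-5-enoate | C=CC/C(C)=C/COC(=O)C[C@@H](O)CC(C)=C | intermediate
8 | dilithium enolate alkoxide of 7 (formed in the flask; C6 chain cis to the enolate oxygen) | [Li+].[Li+].C=CC/C(C)=C/CO/C([O-])=C/[C@@H]([O-])CC(C)=C | intermediate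
9 | (2S,3S)-3-hydroxy-5-methyl-2-[(3S)-3-methylhexa-1,5-dien-3-yl]hex-5-enoic acid | OC(=O)[C@H]([C@@H](O)CC(C)=C)[C@](C)(C=C)CC=C | intermediate
10 | (1S,2S,7S)-2-ethenyl-7-hydroxy-2,5-dimethylcyclohept-4-ene-1-carboxylic acid | OC(=O)[C@@H]1[C@@H](O)CC(C)=CC[C@@]1(C)C=C | intermediate
11 | (1S,2S,7S)-2-ethenyl-7-hydroxy-N-methoxy-N,2,5-trimethylcyclohept-4-ene-1-carboxamide | CON(C)C(=O)[C@@H]1[C@@H](O)CC(C)=CC[C@@]1(C)C=C | intermediate
12 | 1-[(1S,2S,7S)-2-ethenyl-7-hydroxy-2,5-dimethylcyclohept-4-en-1-yl]prop-2-en-1-one | C=CC(=O)[C@@H]1[C@@H](O)CC(C)=CC[C@@]1(C)C=C | intermediate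
13 | (3S)-3-[(1S,2S,7S)-2-ethenyl-7-hydroxy-2,5-dimethylcyclohept-4-en-1-yl]-4-methylpent-1-en-3-ol | C=C[C@@](O)(C(C)C)[C@@H]1[C@@H](O)CC(C)=CC[C@@]1(C)C=C | intermediate
14 | (3S,3aS,4S,8aS)-6,8a-dimethyl-3-(propan-2-yl)-3,3a,4,5,8,8a-hexahydroazulene-3,4-diol | O[C@H]1CC(C)=CC[C@@]2(C)C=C[C@@](O)(C(C)C)[C@H]12 | intermediate
15 | (3R,3aS,4S,8aR)-6,8a-dimethyl-3-(propan-2-yl)-1,2,3,3a,4,5,8,8a-octahydroazulene-3,4-diol | O[C@H]1CC(C)=CC[C@@]2(C)CC[C@@](O)(C(C)C)[C@H]12 | intermediate
16 | (1R,4R,5S,6S,8R,9S)-8,9-epoxydaucane-4,6-diol (skeleton numbering) | O[C@H]1C[C@@]2(C)O[C@H]2C[C@@]2(C)CC[C@@](O)(C(C)C)[C@H]12 | intermediate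
17 | 3,4-dimethoxybenzoyl chloride | COc1ccc(C(Cl)=O)cc1OC | starting material
18 | CNP0251065.1, the C6 3,4-dimethoxybenzoate of 16 | COc1ccc(C(=O)O[C@H]2C[C@@]3(C)O[C@H]3C[C@@]3(C)CC[C@@](O)(C(C)C)[C@H]23)cc1OC | target

Total step count: 13. Longest linear sequence: 12 steps (from 4, steps 2 to 13).

Steps most likely to fail

Step 5. The lithium ester enolate may fragment (loss of the allylic alkoxide through a ketene) before the congested bond between a tertiary and a quaternary carbon forms, and facial selectivity may erode if chelation is incomplete. The fallback sets out from 7 and returns at 9. The hydroxyl is silylated (t-BuMe2SiOTf, 2,6-lutidine) to (2E)-3-methylhexa-2,5-dien-1-yl (3S)-3-[(tert-butyldimethylsilyl)oxy]-5-methylhex-5-enoate F1. Lithium diisopropylamide in THF/HMPA at −78 °C with Me3SiCl should give the trimethylsilyl ketene acetal F2 with the same enolate geometry. On warming this should rearrange (Ireland–Claisen of a silyl ketene acetal) and, after aqueous work-up, give the silyloxy acid F3. Bu4NF then returns 9. Stereocontrol here rests on the chair and on 1,2-induction by the silyloxy centre instead of chelation, and any diastereomer would be removed at F3.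

Step 10. The ruthenium alkylidene may load and turn over slowly between two alkenes that both sit on fully substituted carbons, with possible trapping by the neighbouring hydroxyls or double-bond migration. The fallback sets out from 12 and returns at 15. The ring is closed one step earlier, at the ketone level, where the C3 alkene is an unhindered vinyl ketone and no carbinol neighbours the metal. Ring-closing metathesis of 12 should give the bicyclic cyclopentenone F4. Conjugate reduction with [(Ph3P)CuH]6 is chemoselective for the enone and should give the cyclopentanone F5. Addition of i-PrMgCl/CeCl3 from the face of H5 (opposite the angular methyl group and C6) should then give 15 directly, replacing steps 9 to 11.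

Step 11. Chemoselectivity may be lost, by partial reduction of the trisubstituted alkene or incomplete reduction of the hindered cyclopentene. The fallback sets out from 14 and returns at 16, with the order of the two alkene reactions reversed. m-Chloroperbenzoic acid with NaHCO3 should epoxidise the more electron-rich trisubstituted C8=C9 bond first, on the face syn to the C6 hydroxyl and anti to the angular methyl group, to give the epoxy cyclopentene diol F6. The only remaining alkene is then reduced with excess diimide (or H2 over Pd/C in ethyl acetate) to give 16.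

Further compounds
F1 | step 5 | (2E)-3-methylhexa-2,5-dien-1-yl (3S)-3-[(tert-butyldimethylsilyl)oxy]-5-methylhex-5-enoate | C=CC/C(C)=C/COC(=O)C[C@@H](O[Si](C)(C)C(C)(C)C)CC(C)=C
F2 | step 5 | trimethylsilyl ketene acetal of F1 (silyloxy-bearing chain cis to the OSiMe3 group) | C=CC/C(C)=C/CO/C(O[Si](C)(C)C)=C/[C@@H](O[Si](C)(C)C(C)(C)C)CC(C)=C
F3 | step 5 | (2S,3S)-3-[(tert-butyldimethylsilyl)oxy]-5-methyl-2-[(3S)-3-methylhexa-1,5-dien-3-yl]hex-5-enoic acid | OC(=O)[C@H]([C@@H](O[Si](C)(C)C(C)(C)C)CC(C)=C)[C@](C)(C=C)CC=C
F4 | step 10 | (3aS,4S,8aS)-4-hydroxy-6,8a-dimethyl-3a,4,5,8-tetrahydroazulen-3(8aH)-one | O[C@H]1CC(C)=CC[C@@]2(C)C=CC(=O)[C@H]12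
F5 | step 10 | (3aS,4S,8aR)-4-hydroxy-6,8a-dimethyl-1,2,3a,4,5,8-hexahydroazulen-3(8aH)-one | O[C@H]1CC(C)=CC[C@@]2(C)CCC(=O)[C@H]12
F6 | step 11 | 8,9-epoxide of 14 on the face of the C6 hydroxyl (2,3-didehydro analogue of 16) | O[C@H]1C[C@@]2(C)O[C@H]2C[C@@]2(C)C=C[C@@](O)(C(C)C)[C@H]12
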